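The depside ester is disconnected at the aryl–oxygen bond between the ester oxygen and carbon 4 of ring B (the methyl benzoate), not at the acyl carbon of ring A (the formylresorcinol acid). The key step exploits crowding at both termini: carbon 1 of ring A lies between the oxygen on carbon 2 and the methyl on carbon 6, carbon 4 of ring B between the methyls on carbons 3 and 5, while the carboxylate oxygen stays exposed. In one operation the ring A carboxylate is O-arylated by a ring B aryl(trimethoxyphenyl)iodonium tosylate, forming only that bond. The precursors are the bis-MOM formyl acid and the iodonium salt; acid removes both MOM groups.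

Key step: step 9

Assumption: 2,4-dihydroxy-3,6-dimethylbenzoic acid (3-methylorsellinic acid) is taken as a catalogue compound, so that the ring A carboxyl is in place from the start and no symmetric dialdehyde has to be oxidised on one side only.

Remark: ring A is numbered from its carboxyl carbon (carbon 1 carboxyl, carbon 2 oxygen, carbon 3 methyl, carbon 4 oxygen, carbon 5 formyl, carbon 6 methyl). Ring B is numbered from its methoxycarbonyl carbon (carbon 1 CO2Me, carbon 2 OMe, carbon 3 methyl, carbon 4 ester oxygen, carbon 5 methyl, carbon 6 methyl). The target is achiral; only the transient chloro ether 11 has a stereocentre, which is racemic and is lost on hydrolysis.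

Step 1
Reactants: 1 2,4,5-trimethylphenol
Product: 3 2-hydroxy-3,5,6-trimethylbenzoic acid, via sodium 2,4,5-trimethylphenoxide 2 (not isolated)
Conditions: NaH, THF, 0 °C to rt; evaporate to dryness; CO2 (50 bar), 150 °C, autoclave; then 2 M HCl
Reagents that add atoms: carbon dioxide, O=C=O
Why: Kolbe–Schmitt carboxylation, in which the dry sodium phenoxide should attack CO2 through position 6 of the phenol, the only position ortho or para to the oxygen that still bears hydrogen, so a single salicylic acid is expected.

Step 2
Reactants: 3 2-hydroxy-3,5,6-trimethylbenzoic acid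
Product: 4 methyl 2-methoxy-3,5,6-trimethylbenzoate
Conditions: MeI (3 equiv), K2CO3 (3 equiv), DMF, 50 °C
Reagents that add atoms: iodomethane, CI
Why: Double SN2 methylation (Williamson ether synthesis plus carboxylate alkylation) takes place at the methyl carbon of MeI, so the crowding around the carboxyl group should not matter, and warm DMF breaks the phenol–carboxyl hydrogen bond.

Step 3
Reactants: 4 methyl 2-methoxy-3,5,6-trimethylbenzoate
Product: 5 methyl 4-iodo-2-methoxy-3,5,6-trimethylbenzoate
Conditions: NIS (1.2 equiv), TFA, TfOH (10 mol %), 0 °C to rt, dark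
Reagents that add atoms: N-iodosuccinimide, O=C1CCC(=O)N1I
Why: Electrophilic aromatic iodination (SEAr) with acid-activated NIS can only substitute carbon 4, the single ring carbon bearing hydrogen, which is activated by its two ortho methyl groups while the ester, twisted out of the ring plane by its ortho neighbours, withdraws little.

Step 4
Reactants: 5 methyl 4-iodo-2-methoxy-3,5,6-trimethylbenzoate, 6 1,3,5-trimethoxybenzene
Product: 8 [3-methoxy-4-(methoxycarbonyl)-2,5,6-trimethylphenyl](2,4,6-trimethoxyphenyl)iodonium tosylate, via hydroxy(tosyloxy)iodoarene 7 (not isolated)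
Conditions: mCPBA (1.1 equiv), TsOH·H2O (1.05 equiv), MeCN, 60 °C; then 6 (1.05 equiv), 60 °C; precipitation with Et2O
Reagents that add atoms: p-toluenesulfonic acid monohydrate, Cc1ccc(S(=O)(=O)O)cc1.O
Why: One-pot diaryliodonium salt synthesis, in which mCPBA and TsOH oxidise the aryl iodide to the trivalent-iodine species 7, whose iodine then substitutes the very electron-rich trimethoxybenzene at a ring carbon (SEAr), after which the salt should precipitate.

Step 5
Reactants: 9 2,4-dihydroxy-3,6-dimethylbenzoic acid
Product: 10 allyl 2,4-dihydroxy-3,6-dimethylbenzoate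
Conditions: allyl bromide (1.2 equiv), KHCO3 (1.2 equiv), DMF, rt to 40 °C
Reagents that add atoms: allyl bromide, C=CCBr
Why: Carboxylate O-alkylation (SN2), in which KHCO3 ionises only the carboxylic acid so that both phenols should stay free, and attack occurs at the allylic carbon, far from the crowded acyl carbon.

Step 6
Reactants: 10 allyl 2,4-dihydroxy-3,6-dimethylbenzoate
Product: 12 allyl 5-formyl-2,4-dihydroxy-3,6-dimethylbenzoate, via chloro(methoxy)methyl arene 11 (not isolated)
Conditions: TiCl4 (3 equiv), Cl2CHOMe (1.5 equiv), CH2Cl2, −10 °C to rt; then 1 M HCl, 0 °C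
Reagents that add atoms: dichloromethyl methyl ether, COC(Cl)Cl; water, O
Why: Rieche formylation, in which the TiCl4-bound phenoxide directs the chloro(methoxy)methyl cation to carbon 5, the only unsubstituted ring carbon (ortho to the oxygen on carbon 4, para to the oxygen on carbon 2), and aqueous acid hydrolyses chloro ether 11 to the aldehyde.

Step 7
Reactants: 12 allyl 5-formyl-2,4-dihydroxy-3,6-dimethylbenzoate
Product: 13 allyl 5-formyl-2,4-bis(methoxymethoxy)-3,6-dimethylbenzoate
Conditions: NaH (2.5 equiv), THF–DMF, 0 °C; MOMCl (3 equiv), 0 °C to rt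
Reagents that add atoms: chloromethyl methyl ether, COCCl
Why: Williamson-type O-alkylation of the bis-phenoxide with the highly reactive chloromethyl methyl ether should cap both chelated phenols, the aldehyde being non-enolisable and the allyl ester inert to NaH at this temperature.

Step 8
Reactants: 13 allyl 5-formyl-2,4-bis(methoxymethoxy)-3,6-dimethylbenzoate
Product: 14 5-formyl-2,4-bis(methoxymethoxy)-3,6-dimethylbenzoic acid
Conditions: Pd(PPh3)4 (5 mol %), N-methylaniline (2 equiv), THF, rt
Reagents that add atoms: none
Why: Tsuji–Trost deallylation, in which zerovalent palladium ionises the allyl–oxygen bond to a π-allyl complex that N-methylaniline intercepts, so the acid is released without attack at its hindered acyl carbon and without touching the aldehyde or the MOM ethers.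

Step 9
Reactants: 14 5-formyl-2,4-bis(methoxymethoxy)-3,6-dimethylbenzoic acid, 8 [3-methoxy-4-(methoxycarbonyl)-2,5,6-trimethylphenyl](2,4,6-trimethoxyphenyl)iodonium tosylate
Product: 17 3-methoxy-4-(methoxycarbonyl)-2,5,6-trimethylphenyl 5-formyl-2,4-bis(methoxymethoxy)-3,6-dimethylbenzoate, via potassium carboxylate 15 (not isolated), via aryl(carboxylato)iodane 16 (not isolated)
Conditions: 14, KOt-Bu (1.0 equiv), THF, 0 °C; solvent exchanged; 8 (1.1 equiv), toluene, 110 °C
Reagents that add atoms: none
Why: Carboxylate 15 should displace tosylate on trivalent iodine to give the T-shaped diaryl(carboxylato)iodane 16, and ligand coupling through a three-centre transition state then joins the carboxylate oxygen to the ipso carbon of ring B (carbon 4) while 2-iodo-1,3,5-trimethoxybenzene leaves with iodine reduced to the monovalent state. The closest known reaction type is the transition-metal-free O-arylation of carboxylic acids by diaryliodonium salts that carry a trimethoxyphenyl dummy ligand, a process known to accept ortho-disubstituted aryl groups and hindered acids. No ring is closed and no stereocentre is formed. The step needs transfer of the ring B aryl instead of the trimethoxyphenyl group, and electronics secure this: ring B carries a para ester and accepts oxygen at its ipso carbon, whereas three methoxy donors make the dummy ring a poor acceptor, so it stays on iodine. Chemoselectivity for the carboxylate is secured by the MOM caps on both phenols and the inertness of the aldehyde, and an aryne side path is excluded because neither aryl ligand has an ortho hydrogen. Steric demand is low because the bond-forming oxygen sits two atoms away from carbon 1 of ring A, and carbon 4 of ring B is reached from an iodine atom already bound to it, not by an external nucleophile.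

Step 10
Reactants: 17 3-methoxy-4-(methoxycarbonyl)-2,5,6-trimethylphenyl 5-formyl-2,4-bis(methoxymethoxy)-3,6-dimethylbenzoate
Product: 18 methyl 4-[(5-formyl-2,4-dihydroxy-3,6-dimethylbenzoyl)oxy]-2-methoxy-3,5,6-trimethylbenzoate (target)
Conditions: 3 M HCl (aq), THF, 40 °C
Reagents that add atoms: none
Why: Acid-catalysed acetal hydrolysis removes both MOM ethers, while the hindered aryl and methyl esters should resist dilute aqueous acid and the fully substituted rings offer no site for the released formaldehyde to attack.

Compound list
1 | 2,4,5-trimethylphenol | Cc1cc(C)c(O)cc1C | starting material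
2 | sodium 2,4,5-trimethylphenoxide | Cc1cc(C)c([O-])cc1C.[Na+] | intermediate
3 | 2-hydroxy-3,5,6-trimethylbenzoic acid | Cc1cc(C)c(O)c(C(=O)O)c1C | intermediate
4 | methyl 2-methoxy-3,5,6-trimethylbenzoate | COC(=O)c1c(C)c(C)cc(C)c1OC | intermediate
5 | methyl 4-iodo-2-methoxy-3,5,6-trimethylbenzoate | COC(=O)c1c(C)c(C)c(I)c(C)c1OC | intermediate
6 | 1,3,5-trimethoxybenzene | COc1cc(OC)cc(OC)c1 | starting material
7 | methyl 4-[hydroxy(tosyloxy)iodo]-2-methoxy-3,5,6-trimethylbenzoate | COC(=O)c1c(C)c(C)c(I(O)OS(=O)(=O)c2ccc(C)cc2)c(C)c1OC | intermediate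
8 | [3-methoxy-4-(methoxycarbonyl)-2,5,6-trimethylphenyl](2,4,6-trimethoxyphenyl)iodonium tosylate | COC(=O)c1c(C)c(C)c([I+]c2c(OC)cc(OC)cc2OC)c(C)c1OC.Cc1ccc(S(=O)(=O)[O-])cc1 | intermediate
9 | 2,4-dihydroxy-3,6-dimethylbenzoic acid | Cc1cc(O)c(C)c(O)c1C(=O)O | starting material
10 | allyl 2,4-dihydroxy-3,6-dimethylbenzoate | C=CCOC(=O)c1c(C)cc(O)c(C)c1O | intermediate
11 | allyl 5-[chloro(methoxy)methyl]-2,4-dihydroxy-3,6-dimethylbenzoate (racemic) | C=CCOC(=O)c1c(C)c(C(Cl)OC)c(O)c(C)c1O | intermediate
12 | allyl 5-formyl-2,4-dihydroxy-3,6-dimethylbenzoate | C=CCOC(=O)c1c(C)c(C=O)c(O)c(C)c1O | intermediate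
13 | allyl 5-formyl-2,4-bis(methoxymethoxy)-3,6-dimethylbenzoate | C=CCOC(=O)c1c(C)c(C=O)c(OCOC)c(C)c1OCOC | intermediate
14 | 5-formyl-2,4-bis(methoxymethoxy)-3,6-dimethylbenzoic acid | COCOc1c(C)c(OCOC)c(C(=O)O)c(C)c1C=O | intermediate
15 | potassium 5-formyl-2,4-bis(methoxymethoxy)-3,6-dimethylbenzoate | COCOc1c(C)c(OCOC)c(C(=O)[O-])c(C)c1C=O.[K+] | intermediate
16 | [3-methoxy-4-(methoxycarbonyl)-2,5,6-trimethylphenyl](2,4,6-trimethoxyphenyl)iodanyl 5-formyl-2,4-bis(methoxymethoxy)-3,6-dimethylbenzoate (T-shaped, trivalent iodine) | COC(=O)c1c(C)c(C)c(I(OC(=O)c2c(C)c(C=O)c(OCOC)c(C)c2OCOC)c2c(OC)cc(OC)cc2OC)c(C)c1OC | intermediate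
17 | 3-methoxy-4-(methoxycarbonyl)-2,5,6-trimethylphenyl 5-formyl-2,4-bis(methoxymethoxy)-3,6-dimethylbenzoate | COC(=O)c1c(C)c(C)c(OC(=O)c2c(C)c(C=O)c(OCOC)c(C)c2OCOC)c(C)c1OC | intermediate
18 | methyl 4-[(5-formyl-2,4-dihydroxy-3,6-dimethylbenzoyl)oxy]-2-methoxy-3,5,6-trimethylbenzoate (achiral) | COC(=O)c1c(C)c(C)c(OC(=O)c2c(C)c(C=O)c(O)c(C)c2O)c(C)c1OC | target

Total step count: 10 (steps 1–4 build the ring B iodonium salt, steps 5–8 the ring A acid, steps 9–10 join them and deprotect).
Longest linear sequence: 6 steps (1, 2, 3, 4, 9, 10; the ring A branch 5, 6, 7, 8, 9, 10 is equally long).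

Steps most likely to fail

Step 9. The ligand coupling may be slow at the doubly flanked carbon 4 of ring B, so that the iodonium carboxylate decomposes thermally, or the oxygen may be delivered to the wrong aryl ligand. The fallback forms the same ester by acyl substitution, with the oxygen placed on ring B beforehand. It sets out from iodide 5 and acid 14. Miyaura borylation of 5 (bis(pinacolato)diboron, Pd(dppf)Cl2, KOAc, dioxane, 90 °C) should give methyl 2-methoxy-3,5,6-trimethyl-4-(4,4,5,5-tetramethyl-1,3,2-dioxaborolan-2-yl)benzoate F1. Oxidation (H2O2, NaOH, THF, 0 °C) should give methyl 4-hydroxy-2-methoxy-3,5,6-trimethylbenzoate F2, and NaH in THF its salt, sodium 3-methoxy-4-(methoxycarbonyl)-2,5,6-trimethylphenoxide F3. Acid 14 would be converted under neutral conditions (1-chloro-N,N,2-trimethylprop-1-en-1-amine, CH2Cl2, rt) into 5-formyl-2,4-bis(methoxymethoxy)-3,6-dimethylbenzoyl chloride F4. Acylation of F3 by F4 (THF, 60 °C) is helped by the acylium-like character of ortho-disubstituted benzoyl chlorides. The fallback comes back to the route at compound 17.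

Step 3. Ring iodination may stay incomplete at a position that has no oxygen donor ortho or para to it, with benzylic oxidation or acid-induced ester cleavage taking over on forcing. The fallback sets out from compound 4 and brings in the halogen as bromine. Br2 with catalytic FeBr3 (CH2Cl2, 0 °C, dark) should give methyl 4-bromo-2-methoxy-3,5,6-trimethylbenzoate F5. A copper-catalysed aromatic Finkelstein exchange (CuI, NaI, trans-N,N'-dimethylcyclohexane-1,2-diamine, dioxane, 110 °C) then swaps bromine for iodine. The fallback comes back to the route at compound 5.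

Step 1. Carboxylation under pressure may be incomplete or reverse at the temperature required, and traces of moisture protonate the phenoxide. The fallback sets out from compound 1 and introduces the carboxyl carbon by halogen–metal exchange. NBS (MeCN, 0 °C) should brominate the only free ortho position to give 2-bromo-3,4,6-trimethylphenol F6. MeI and K2CO3 in DMF should give 3-bromo-2-methoxy-1,4,5-trimethylbenzene F7. n-BuLi (THF, −78 °C) should give (2-methoxy-3,5,6-trimethylphenyl)lithium F8, which is quenched with methyl chloroformate. The fallback comes back to the route at compound 4, bypassing compound 3.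

Further compounds
F1 | step 9 | methyl 2-methoxy-3,5,6-trimethyl-4-(4,4,5,5-tetramethyl-1,3,2-dioxaborolan-2-yl)benzoate | COC(=O)c1c(C)c(C)c(B2OC(C)(C)C(C)(C)O2)c(C)c1OC
F2 | step 9 | methyl 4-hydroxy-2-methoxy-3,5,6-trimethylbenzoate | COC(=O)c1c(C)c(C)c(O)c(C)c1OC
F3 | step 9 | sodium 3-methoxy-4-(methoxycarbonyl)-2,5,6-trimethylphenoxide | COC(=O)c1c(C)c(C)c([O-])c(C)c1OC.[Na+]
F4 | step 9 | 5-formyl-2,4-bis(methoxymethoxy)-3,6-dimethylbenzoyl chloride | COCOc1c(C)c(OCOC)c(C(=O)Cl)c(C)c1C=O
F5 | step 3 | methyl 4-bromo-2-methoxy-3,5,6-trimethylbenzoate | COC(=O)c1c(C)c(C)c(Br)c(C)c1OC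
F6 | step 1 | 2-bromo-3,4,6-trimethylphenol | Cc1cc(C)c(O)c(Br)c1C
F7 | step 1 | 3-bromo-2-methoxy-1,4,5-trimethylbenzene | Cc1cc(C)c(OC)c(Br)c1C
F8 | step 1 | (2-methoxy-3,5,6-trimethylphenyl)lithium | [Li]c1c(OC)c(C)cc(C)c1C
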